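**Numbering used throughout.** 1 lactate dioxolanone, 2 allyl bromide, 3 enolate of 1, 4 allylated dioxolanone, 5 Weinreb amide, 6 (Z)-enynol, 7 its silyl ether, 8 acetylide of 7, 9 hydroxy ynone, 10 allyl furanone, 11 diol, 12 aldehyde, 13 methyl propiolate, 14 formaldehyde, 15 iodoacrylate, 16 hydroxy ester, 17 hydroxymethyl butenolide, 18 bromomethyl butenolide, 19 allylic alcohol, 20 enal, 21 allylchromium, 22 macrocyclic 6-epi alcohol, 23 methyl angelate, 24 angelyl alcohol, 25 epoxy alcohol, 26 epoxy acid, 27 target.

Assumption: the SMILES is read as the (6S,7R,8S,10R) ring with a 4Z alkene and a (2R,3R)-epoxy ester whose methyl groups are trans on the oxirane; germacrane numbering (C1 ketone to C15) is used for ring atoms.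

## Analysis of the target

Compound 27 is a furanoheliangolide: a ten-membered carbocycle (C1–C10) bridged from C3 to C10 by the oxygen of a 3(2H)-furanone ring (O, C3, C2, C1, C10), which makes an 11-oxabicyclo[6.2.1]undecane. A trans-fused α-methylene-γ-butyrolactone (C7, C8, O8, C12, C11, exocyclic C11=C13) sits on C7–C8, and O6 carries a (2R,3R)-2,3-epoxy-2-methylbutanoate. The ring stereocentres are C6 (S), C7 (R) and C8 (S), contiguous, with H6 and H7 cis and H7 and H8 trans, and the quaternary C10 (R), which is remote from this triad; the acyl group adds two more, and C4=C5 is Z. Sensitive groups are the α-methylene lactone (Michael acceptor), the cross-conjugated vinylogous ester C1(=O)–C2=C3(O)–C4=C5 (attacked by hydrides and organometals), the glycidic ester (acid- and nucleophile-labile) and the Z-trisubstituted alkene. The difficulties are the strain of the bridged ten-membered ring, the correlation of C10 with the C6–C8 triad, and the two oxygens O6 and O8 flanking C7, which any lactonisation-based route must tell apart. The feature used here is that O8 is already the lactone oxygen and C7 lies γ to C13 across C11. The α-methylene lactone is therefore the allylic transposition product of a 3-(halomethyl)but-2-enolide (C7=C11 in the ring, halide on C13). The intact lactone can thus deliver C7 as the nucleophilic γ-carbon of an allylmetal to a C6 aldehyde: one C–C bond closes the carbocycle, creates C6 and C7, unveils C11=C13 and leaves O6 as the only free hydroxyl.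

## Retrosynthetic reasoning

The ester C6–O bond is cut last, 27 to alcohol 22 and acid 26. The ring closure planned below is expected to give the 6-epi alcohol, so the esterification is planned with inversion: one step both acylates and corrects C6.

The key cut is the C6–C7 bond of 22, leading to enal 20 through the allylchromium 21. It is cut here and not at C7–C8 because the lactone stays intact, so the new carbinol is O6 alone and no lactone regiochemistry arises. C7 adds on the face of the planar butenolide away from C9 (trans lactone), and the shift of the double bond to C11=C13 installs the exocyclic methylene without a later base-mediated methylenation. The forward reaction has to close a strained ring intramolecularly and react only at the aldehyde.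

Enal 20 is taken back through allylic alcohol 19 and bromide 18 to hydroxymethyl butenolide 17 by functional group changes only, so that the allylic bromide and the aldehyde appear last.

Butenolide 17 is cut at C7–C8 and O8–C12 into aldehyde 12 and iodoacrylate 15. A nickel/chromium-mediated alkenylation of the aldehyde followed by lactonisation makes the ring in one operation and sets C8 under ligand control.

Aldehyde 12 comes from the allyl group of furanone 10 by oxidative cleavage of its only isolated alkene. The allyl group therefore supplies C9 and C8.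

Furanone 10 is opened at O–C3 to hydroxy ynone 9, which is cut at C1–C2 into Weinreb amide 5 and alkyne 7. Alkyne 7 carries the Z-C4=C5 bond ready-made from the commercial enynol 6.

The quaternary C10 of 5 is traced through 4 to dioxolanone 1 and allyl bromide 2, so that C10 comes from the chiral pool with the configuration fixed by a temporary acetal stereocentre.

Iodoacrylate 15 is cut into 13 and 14, and acid 26 is traced through 25 and 24 to 23.

## Alternatives that were turned down

Alternative 1: The textbook route forms the furanone last by transannular cyclisation of the ten-membered α′-hydroxy ynone A1. A1 is closed by intramolecular Barbier allylation of the open-chain bromide A2 onto the C8 aldehyde (C7–C8 bond, lactonisation onto O8). It was turned down because A2 needs the C6 stereocentre and a γ-oxygenated 2-(bromomethyl)enoate terminus, which together cost about six further linear operations. The allylmetal made from A2 also carries an oxygen leaving group on C6 and is prone to 1,4-elimination of that oxygen. Finally, the ynone carbonyl must be masked during the metal-mediated closure, which adds protecting-group steps, and A1 holds an alkyne inside a ten-membered ring.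

Alternative 2: Oxonium ylide formation and [2,3]-sigmatropic ring expansion of the sugar-derived diazoketone dihydropyran A3 would give bicycle A4. The pyran oxygen becomes the furanone oxygen, C4=C5 is Z by construction, and C9–C10 and the quaternary C10 form in one step. It was turned down because the shift necessarily leaves a C7=C8 alkene. Adding C11 to C7 and O8 to C8 trans across it, next to a second allylic position, costs at least six further operations with regiochemical ambiguity. A3 itself has no short access from a commercial glycal, because the ring methyl group has to be introduced first, and C2=C3 must still be introduced after the shift.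

Alternative 3: Ring-closing metathesis of the divinyl compound A5 at C7=C8 would give the Z-cycloalkene A6. It closes the ring from cheap precursors, but the metathesis is reversible for a strained bridged ten-membered ring, and it ends at the same C7=C8 alkene as Alternative 2. The lactone would have to be annulated afterwards by epoxidation, C7-selective alkynylation and carbonylation, with both O6 and O8 competing for the acyl group.

Key step: step 12

## Route

Step 1
Reactants: 1 (2S,5S)-2-tert-butyl-5-methyl-1,3-dioxolan-4-one; 2 allyl bromide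
Product: 4 (2S,5R)-2-tert-butyl-5-methyl-5-(prop-2-en-1-yl)-1,3-dioxolan-4-one, via lithium enolate 3 (not isolated)
Conditions: LiN(i-Pr)2, THF, −78 °C; then 2, −78 → −30 °C
Reagents that add atoms: none
Why: Enolate alkylation with self-regeneration of the stereocentre: the planar enolate 3 is attacked trans to the tert-butyl group of the intact acetal centre, so allyl replaces H with retention and fixes the future C10 as R.

Step 2
Reactants: 4 (2S,5R)-2-tert-butyl-5-methyl-5-(prop-2-en-1-yl)-1,3-dioxolan-4-one
Product: 5 (R)-2-hydroxy-N-methoxy-N,2-dimethylpent-4-enamide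
Conditions: MeNH(OMe)·HCl, i-PrMgCl, THF, −20 → 0 °C; aq. NH4Cl
Reagents that add atoms: N,O-dimethylhydroxylamine hydrochloride, CNOC.Cl
Why: Aminolysis of the activated acetal-ester by the magnesium amide gives the Weinreb amide and releases pivalaldehyde; the quaternary centre is not involved.

Step 3
Reactants: 6 (Z)-3-methylpent-2-en-4-yn-1-ol
Product: 7 tert-butyldimethyl{[(2Z)-3-methylpent-2-en-4-yn-1-yl]oxy}silane
Conditions: t-BuMe2SiCl, imidazole, DMF, 0 °C → rt
Reagents that add atoms: tert-butyldimethylsilyl chloride, C[Si](C)(Cl)C(C)(C)C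
Why: Silylation masks the primary hydroxyl, which would otherwise quench the acetylide and later add to the activated alkyne to give a furan.

Step 4
Reactants: 5 (R)-2-hydroxy-N-methoxy-N,2-dimethylpent-4-enamide; 7 tert-butyldimethyl{[(2Z)-3-methylpent-2-en-4-yn-1-yl]oxy}silane
Product: 9 (4R,8Z)-10-[(tert-butyldimethylsilyl)oxy]-4-hydroxy-4,8-dimethyldeca-1,8-dien-6-yn-5-one, via lithium acetylide 8 (not isolated)
Conditions: 7, n-BuLi, THF, −78 °C; then 5, −78 → −20 °C; aq. NH4Cl
Reagents that add atoms: none
Why: Weinreb ketone synthesis: excess acetylide first deprotonates the tertiary hydroxyl, then adds once because the chelated tetrahedral intermediate survives until work-up; the Z-alkene and C10 are untouched.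

Step 5
Reactants: 9 (4R,8Z)-10-[(tert-butyldimethylsilyl)oxy]-4-hydroxy-4,8-dimethyldeca-1,8-dien-6-yn-5-one
Product: 10 (2R)-5-[(2Z)-4-[(tert-butyldimethylsilyl)oxy]but-2-en-2-yl]-2-methyl-2-(prop-2-en-1-yl)furan-3(2H)-one
Conditions: Ph3PAuCl (cat.), AgOTf (cat.), toluene, rt
Reagents that add atoms: none
Why: Gold-catalysed 5-endo-dig hydroalkoxylation of the α′-hydroxy ynone forms the 3(2H)-furanone (O–C3 bond) under neutral conditions, which should preserve the Z-alkene and the quaternary centre.

Step 6
Reactants: 10 (2R)-5-[(2Z)-4-[(tert-butyldimethylsilyl)oxy]but-2-en-2-yl]-2-methyl-2-(prop-2-en-1-yl)furan-3(2H)-one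
Product: 12 2-[(2R)-5-[(2Z)-4-[(tert-butyldimethylsilyl)oxy]but-2-en-2-yl]-2-methyl-3-oxo-2,3-dihydrofuran-2-yl]acetaldehyde, via diol 11 (not isolated)
Conditions: OsO4 (cat.), NaIO4, 2,6-lutidine, dioxane/H2O, rt
Reagents that add atoms: sodium periodate, [Na+].[O-]I(=O)(=O)=O; water, O
Why: Lemieux–Johnson cleavage; the monosubstituted vinyl group is the only electron-neutral, unhindered alkene, whereas C2=C3 and C4=C5 belong to the electron-poor vinylogous ester and C4=C5 is shielded by the allylic silyl ether.

Step 7
Reactants: 13 methyl propiolate; 14 formaldehyde (as paraformaldehyde)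
Product: 15 methyl (2Z)-2-(hydroxymethyl)-3-iodoprop-2-enoate
Conditions: MgI2, CH2Cl2, 0 °C → rt
Reagents that add atoms: magnesium diiodide, [Mg+2].[I-].[I-]
Why: Halo-aldol (β-iodo Morita–Baylis–Hillman) reaction: iodide adds to the ynoate, and the magnesium allenolate is hydroxymethylated at the α-carbon anti to iodine, which places iodine cis to the ester.

Step 8
Reactants: 12 2-[(2R)-5-[(2Z)-4-[(tert-butyldimethylsilyl)oxy]but-2-en-2-yl]-2-methyl-3-oxo-2,3-dihydrofuran-2-yl]acetaldehyde; 15 methyl (2Z)-2-(hydroxymethyl)-3-iodoprop-2-enoate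
Product: 17 (5S)-5-{[(2R)-5-[(2Z)-4-[(tert-butyldimethylsilyl)oxy]but-2-en-2-yl]-2-methyl-3-oxo-2,3-dihydrofuran-2-yl]methyl}-3-(hydroxymethyl)furan-2(5H)-one, via hydroxy ester 16 (not isolated)
Conditions: CrCl2, NiCl2 (cat.), chiral sulfonamide–oxazoline ligand, Et3N, THF, rt; aq. NH4Cl
Reagents that add atoms: none
Why: Asymmetric Nozaki–Hiyama–Kishi alkenylation: the carbon–iodine bond of 15 is activated by nickel and passed to chromium with retention of alkene geometry, the organochromium adds only to the aldehyde, and the alkoxide cis to the ester lactonises to the butenolide; the C8 carbinol (S) is set by the chiral ligand on chromium because the remote C10 centre gives little bias.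

Step 9
Reactants: 17 (5S)-5-{[(2R)-5-[(2Z)-4-[(tert-butyldimethylsilyl)oxy]but-2-en-2-yl]-2-methyl-3-oxo-2,3-dihydrofuran-2-yl]methyl}-3-(hydroxymethyl)furan-2(5H)-one
Product: 18 (5S)-3-(bromomethyl)-5-{[(2R)-5-[(2Z)-4-[(tert-butyldimethylsilyl)oxy]but-2-en-2-yl]-2-methyl-3-oxo-2,3-dihydrofuran-2-yl]methyl}furan-2(5H)-one
Conditions: CBr4, PPh3, CH2Cl2, 0 °C
Reagents that add atoms: tetrabromomethane, BrC(Br)(Br)Br
Why: Appel bromination of the primary allylic alcohol under neutral conditions, which avoids base-induced epimerisation of the acidic butenolide γ-position (C8).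

Step 10
Reactants: 18 (5S)-3-(bromomethyl)-5-{[(2R)-5-[(2Z)-4-[(tert-butyldimethylsilyl)oxy]but-2-en-2-yl]-2-methyl-3-oxo-2,3-dihydrofuran-2-yl]methyl}furan-2(5H)-one
Product: 19 (5S)-3-(bromomethyl)-5-{[(2R)-5-[(2Z)-4-hydroxybut-2-en-2-yl]-2-methyl-3-oxo-2,3-dihydrofuran-2-yl]methyl}furan-2(5H)-one
Conditions: aq. HF, MeCN, 0 °C
Reagents that add atoms: none
Why: Acidic fluoride desilylation of the primary silyl ether; no amine or free fluoride salt is present that could displace the allylic bromide.

Step 11
Reactants: 19 (5S)-3-(bromomethyl)-5-{[(2R)-5-[(2Z)-4-hydroxybut-2-en-2-yl]-2-methyl-3-oxo-2,3-dihydrofuran-2-yl]methyl}furan-2(5H)-one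
Product: 20 (2Z)-3-[(5R)-5-{[(2S)-4-(bromomethyl)-5-oxo-2,5-dihydrofuran-2-yl]methyl}-5-methyl-4-oxo-4,5-dihydrofuran-2-yl]but-2-enal
Conditions: MnO2, CH2Cl2, rt, dark
Reagents that add atoms: none
Why: Neutral heterogeneous oxidation of the dienylic alcohol; it should leave the allylic bromide alone and keep the Z-enal from isomerising, and 20 is used at once.

Step 12
Reactants: 20 (2Z)-3-[(5R)-5-{[(2S)-4-(bromomethyl)-5-oxo-2,5-dihydrofuran-2-yl]methyl}-5-methyl-4-oxo-4,5-dihydrofuran-2-yl]but-2-enal
Product: 22 6α-hydroxy-1-oxo-3,10-epoxygermacra-2,4(Z),11(13)-trien-12,8α-olide, the C6 epimer (6R,7S,8S,10R by the sequence rules) of the alcohol of 27, via allylchromium 21 (not isolated)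
Conditions: CrCl2, THF, high dilution (slow addition of 20), rt; aq. NH4Cl
Reagents that add atoms: none
Why: Two single-electron transfers from CrCl2 turn the allylic bromide into the allylchromium 21 (trivalent chromium on C13), which adds to the aldehyde through its γ-carbon C7 in a six-membered chair with chromium bridging O6 and C13, shifting the double bond to C11=C13 (Nozaki–Hiyama allylation). The closest known reaction types are chromium-mediated ring closures of allylic bromides onto aldehydes in ten- to fourteen-membered terpenoid carbocycles, and the intermolecular γ-allylation of aldehydes by 3-(bromomethyl)butenolides. The one ring closed is the ten-membered carbocycle, by C6–C7 bond formation as a 1,2-addition exo to the aldehyde carbonyl, so the bond-forming event itself is the small chair and not a ten-membered array. C7 should be attacked on the face of the planar butenolide opposite to the C8–C9 bond, which gives the trans-fused lactone (H7α, H8β). C6 is set by the chair: the allyl unit is locked E because C8 is trans to C13 across C7=C11, so C5 and C8 both sit equatorial and the anti adduct results, which is the 6α-alcohol needed for the invertive esterification. Selectivity rests on high dilution against intermolecular allylation and on the inertness of allylchromium species towards the furanone ketone, the lactone and the exocyclic methylene product. Closure is helped by the cis C4=C5 bond and by the furanone holding C3 and C10 close, which fold the chain back on the butenolide. The step also needs γ-attack and not α-attack through C13, which the cyclic transition state enforces.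

Step 13
Reactants: 23 methyl angelate
Product: 24 (2Z)-2-methylbut-2-en-1-ol
Conditions: i-Bu2AlH, CH2Cl2, −78 °C; aq. potassium sodium tartrate
Reagents that add atoms: none
Why: 1,2-Reduction of the enoate to the allylic alcohol at low temperature without touching the Z-alkene.

Step 14
Reactants: 24 (2Z)-2-methylbut-2-en-1-ol
Product: 25 [(2S,3R)-2,3-dimethyloxiran-2-yl]methanol
Conditions: Ti(Oi-Pr)4, L-(+)-diethyl tartrate, t-BuOOH, 4 Å molecular sieves, CH2Cl2, −20 °C
Reagents that add atoms: tert-butyl hydroperoxide, CC(C)(C)OO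
Why: Sharpless asymmetric epoxidation; the L-(+)-tartrate complex delivers oxygen to the face that gives the (2S,3R)-epoxide, as with other Z-3-substituted allylic alcohols, and the syn addition keeps the methyl groups trans.

Step 15
Reactants: 25 [(2S,3R)-2,3-dimethyloxiran-2-yl]methanol
Product: 26 (2R,3R)-2,3-dimethyloxirane-2-carboxylic acid
Conditions: RuCl3 (cat.), NaIO4, CCl4/MeCN/H2O, rt
Reagents that add atoms: sodium periodate, [Na+].[O-]I(=O)(=O)=O; water, O
Why: RuO4 oxidation of the primary epoxy alcohol to the glycidic acid without opening the epoxide; the C2 descriptor changes only because the substituent priorities change.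

Step 16
Reactants: 22 6α-hydroxy-1-oxo-3,10-epoxygermacra-2,4(Z),11(13)-trien-12,8α-olide; 26 (2R,3R)-2,3-dimethyloxirane-2-carboxylic acid
Product: 27 (4Z,6S,7R,8S,10R)-1-oxo-3,10-epoxygermacra-2,4,11(13)-trien-12,8-olid-6-yl (2R,3R)-2,3-dimethyloxirane-2-carboxylate
Conditions: PPh3, i-PrO2C–N=N–CO2i-Pr, toluene, 0 °C → rt
Reagents that add atoms: none
Why: Mitsunobu esterification: the alkoxyphosphonium of the secondary allylic alcohol is displaced by the relatively acidic glycidic carboxylate with inversion, turning 6α-OH into the 6β-ester (6S); attack at the tertiary, conjugated C4 is disfavoured.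

## Compound list

1 | (2S,5S)-2-tert-butyl-5-methyl-1,3-dioxolan-4-one | C[C@@H]1O[C@@H](OC1=O)C(C)(C)C | starting material
2 | allyl bromide | C=CCBr | starting material
3 | lithium (2S)-2-tert-butyl-5-methyl-1,3-dioxol-4-olate | CC1=C(O[Li])O[C@H](O1)C(C)(C)C | intermediate
4 | (2S,5R)-2-tert-butyl-5-methyl-5-(prop-2-en-1-yl)-1,3-dioxolan-4-one | C=CC[C@@]1(C)O[C@@H](OC1=O)C(C)(C)C | intermediate
5 | (R)-2-hydroxy-N-methoxy-N,2-dimethylpent-4-enamide | C=CC[C@@](C)(O)C(=O)N(C)OC | intermediate
6 | (Z)-3-methylpent-2-en-4-yn-1-ol | C#C/C(C)=C\CO | starting material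
7 | tert-butyldimethyl{[(2Z)-3-methylpent-2-en-4-yn-1-yl]oxy}silane | C#C/C(C)=C\CO[Si](C)(C)C(C)(C)C | intermediate
8 | lithium acetylide of 7 | [Li]C#C/C(C)=C\CO[Si](C)(C)C(C)(C)C | intermediate
9 | (4R,8Z)-10-[(tert-butyldimethylsilyl)oxy]-4-hydroxy-4,8-dimethyldeca-1,8-dien-6-yn-5-one | C=CC[C@@](C)(O)C(=O)C#C/C(C)=C\CO[Si](C)(C)C(C)(C)C | intermediate
10 | (2R)-5-[(2Z)-4-[(tert-butyldimethylsilyl)oxy]but-2-en-2-yl]-2-methyl-2-(prop-2-en-1-yl)furan-3(2H)-one | C=CC[C@@]1(C)OC(=CC1=O)/C(C)=C\CO[Si](C)(C)C(C)(C)C | intermediate
11 | (2R)-5-[(2Z)-4-[(tert-butyldimethylsilyl)oxy]but-2-en-2-yl]-2-(2,3-dihydroxypropyl)-2-methylfuran-3(2H)-one (both carbinol epimers) | OCC(O)C[C@@]1(C)OC(=CC1=O)/C(C)=C\CO[Si](C)(C)C(C)(C)C | intermediate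
12 | 2-[(2R)-5-[(2Z)-4-[(tert-butyldimethylsilyl)oxy]but-2-en-2-yl]-2-methyl-3-oxo-2,3-dihydrofuran-2-yl]acetaldehyde | O=CC[C@@]1(C)OC(=CC1=O)/C(C)=C\CO[Si](C)(C)C(C)(C)C | intermediate
13 | methyl propiolate | C#CC(=O)OC | starting material
14 | formaldehyde (as paraformaldehyde) | C=O | starting material
15 | methyl (2Z)-2-(hydroxymethyl)-3-iodoprop-2-enoate | I/C=C(/CO)C(=O)OC | intermediate
16 | methyl (2Z,4S)-5-[(2R)-5-[(2Z)-4-[(tert-butyldimethylsilyl)oxy]but-2-en-2-yl]-2-methyl-3-oxo-2,3-dihydrofuran-2-yl]-4-hydroxy-2-(hydroxymethyl)pent-2-enoate | COC(=O)/C(CO)=C\[C@@H](O)C[C@@]1(C)OC(=CC1=O)/C(C)=C\CO[Si](C)(C)C(C)(C)C | intermediate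
17 | (5S)-5-{[(2R)-5-[(2Z)-4-[(tert-butyldimethylsilyl)oxy]but-2-en-2-yl]-2-methyl-3-oxo-2,3-dihydrofuran-2-yl]methyl}-3-(hydroxymethyl)furan-2(5H)-one | OCC1=C[C@H](C[C@@]2(C)OC(=CC2=O)/C(C)=C\CO[Si](C)(C)C(C)(C)C)OC1=O | intermediate
18 | (5S)-3-(bromomethyl)-5-{[(2R)-5-[(2Z)-4-[(tert-butyldimethylsilyl)oxy]but-2-en-2-yl]-2-methyl-3-oxo-2,3-dihydrofuran-2-yl]methyl}furan-2(5H)-one | BrCC1=C[C@H](C[C@@]2(C)OC(=CC2=O)/C(C)=C\CO[Si](C)(C)C(C)(C)C)OC1=O | intermediate
19 | (5S)-3-(bromomethyl)-5-{[(2R)-5-[(2Z)-4-hydroxybut-2-en-2-yl]-2-methyl-3-oxo-2,3-dihydrofuran-2-yl]methyl}furan-2(5H)-one | BrCC1=C[C@H](C[C@@]2(C)OC(=CC2=O)/C(C)=C\CO)OC1=O | intermediate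
20 | (2Z)-3-[(5R)-5-{[(2S)-4-(bromomethyl)-5-oxo-2,5-dihydrofuran-2-yl]methyl}-5-methyl-4-oxo-4,5-dihydrofuran-2-yl]but-2-enal | BrCC1=C[C@H](C[C@@]2(C)OC(=CC2=O)/C(C)=C\C=O)OC1=O | intermediate
21 | dichlorochromium allyl species derived from 20 (trivalent chromium on C13) | Cl[Cr](Cl)CC1=C[C@H](C[C@@]2(C)OC(=CC2=O)/C(C)=C\C=O)OC1=O | intermediate
22 | 6α-hydroxy-1-oxo-3,10-epoxygermacra-2,4(Z),11(13)-trien-12,8α-olide (6R,7S,8S,10R) | C=C1C(=O)O[C@H]2C[C@@]3(C)OC(=CC3=O)/C(C)=C\[C@@H](O)[C@H]12 | intermediate
23 | methyl angelate, methyl (2Z)-2-methylbut-2-enoate | C/C=C(/C)C(=O)OC | starting material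
24 | (2Z)-2-methylbut-2-en-1-ol | C/C=C(/C)CO | intermediate
25 | [(2S,3R)-2,3-dimethyloxiran-2-yl]methanol | OC[C@]1(C)O[C@@H]1C | intermediate
26 | (2R,3R)-2,3-dimethyloxirane-2-carboxylic acid | OC(=O)[C@]1(C)O[C@@H]1C | intermediate
27 | (4Z,6S,7R,8S,10R)-1-oxo-3,10-epoxygermacra-2,4,11(13)-trien-12,8-olid-6-yl (2R,3R)-2,3-dimethyloxirane-2-carboxylate | C=C1C(=O)O[C@H]2C[C@@]3(C)OC(=CC3=O)/C(C)=C\[C@H](OC(=O)[C@]3(C)O[C@@H]3C)[C@H]12 | target

## Step count and risk

Total step count: 16. Longest linear sequence: 11 steps (steps 1, 2, 4, 5, 6, 8, 9, 10, 11, 12, 16).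

**Step 12 (key step).** The most likely failures are intermolecular allylation and oligomerisation, because the strained bridged ring closes slowly. Less likely are attack on the wrong face of the butenolide, which would fuse the lactone cis, an unexpected sense at C6, and translactonisation of the chromium alkoxide at O6 onto C12 before the quench. Fallback, from 19 back to 22: the ring is first closed as an unstrained ether and then contracted. Intramolecular Williamson etherification of 19 (Ag2O, high dilution) should give the thirteen-membered allylic ether F1, in which O6 is tied to C13. Deprotonation at C6 (LiN(SiMe3)2, THF, −78 °C) gives a carbanion that is vinylogous to the furanone carbonyl. A [2,3]-Wittig ring contraction through a five-membered transition state should then form C6–C7, release the C6 hydroxyl and shift the alkene to C11=C13, rejoining the route at 22. If the other C6 epimer forms instead, it would be esterified without inversion as described under step 16.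

**Step 8.** The risk is poor facial selectivity at C8, because the ligand has to override whatever bias the remote C10 centre exerts, together with loss of the β-oxygenated aldehyde by elimination under the amine. Fallback, from 12 back to 18: vinylmagnesium bromide at −78 °C should add only to the aldehyde and give the allylic alcohols F2 as both C8 epimers. A Sharpless kinetic resolution (Ti(Oi-Pr)4, t-BuOOH, D-(−)-diisopropyl tartrate, the tartrate enantiomer that epoxidises the 8R epimer faster) leaves the (8S)-alcohol F3. Carbodiimide esterification with 2-(bromomethyl)acrylic acid gives the diene ester F4. Ring-closing metathesis with the second-generation Grubbs catalyst then closes the butenolide and delivers 18 directly.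

**Step 16.** The risks are elimination of the activated C6 oxygen, SN2′ displacement at C4 in place of clean SN2 displacement at the hindered C6, and conjugate addition of the phosphine to the methylene lactone. Fallback, from 22 back to 27: oxidation with Dess–Martin periodinane gives the C6 ketone F5. Luche reduction (NaBH4, CeCl3, −78 °C) from the outer face of the ring should give the 6β-alcohol F6. Yamaguchi esterification of F6 with 26 (2,4,6-trichlorobenzoyl chloride, Et3N, DMAP) proceeds with retention and gives 27.

**Step 6.** The risk is competing dihydroxylation of the trisubstituted C4=C5 alkene, and retro-oxa-Michael opening of the furanone in the β-oxygenated aldehyde. Fallback, from 4 back to 12: the allyl group is cleaved before any other alkene is present. Ozonolysis of 4 in methanol with reductive work-up (Me2S) and acetalisation (HC(OMe)3, TsOH) gives the dimethyl acetal F7. Aminolysis as in step 2 then gives the Weinreb amide F8, addition of acetylide 8 as in step 4 gives the hydroxy ynone F9, and gold-catalysed cyclisation as in step 5 gives the furanone acetal F10. Mild acid hydrolysis of the furanone acetal F10 (pyridinium tosylate, wet acetone) then releases 12.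

## Further compounds

F1 | step 12 | thirteen-membered allylic ether of 19 (O6 bonded to C13; 8S,10R; 4Z) | O=C1O[C@H]2C[C@@]3(C)OC(=CC3=O)/C(C)=C\COCC1=C2
F2 | step 8 | (2R)-5-[(2Z)-4-[(tert-butyldimethylsilyl)oxy]but-2-en-2-yl]-2-(2-hydroxybut-3-en-1-yl)-2-methylfuran-3(2H)-one (both carbinol epimers) | C=CC(O)C[C@@]1(C)OC(=CC1=O)/C(C)=C\CO[Si](C)(C)C(C)(C)C
F3 | step 8 | (2R)-5-[(2Z)-4-[(tert-butyldimethylsilyl)oxy]but-2-en-2-yl]-2-[(2S)-2-hydroxybut-3-en-1-yl]-2-methylfuran-3(2H)-one | C=C[C@@H](O)C[C@@]1(C)OC(=CC1=O)/C(C)=C\CO[Si](C)(C)C(C)(C)C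
F4 | step 8 | (2S)-1-[(2R)-5-[(2Z)-4-[(tert-butyldimethylsilyl)oxy]but-2-en-2-yl]-2-methyl-3-oxo-2,3-dihydrofuran-2-yl]but-3-en-2-yl 2-(bromomethyl)prop-2-enoate | C=C(CBr)C(=O)O[C@H](C=C)C[C@@]1(C)OC(=CC1=O)/C(C)=C\CO[Si](C)(C)C(C)(C)C
F5 | step 16 | 1,6-dioxo-3,10-epoxygermacra-2,4(Z),11(13)-trien-12,8α-olide | C=C1C(=O)O[C@H]2C[C@@]3(C)OC(=CC3=O)/C(C)=C\C(=O)[C@H]12
F6 | step 16 | 6β-hydroxy-1-oxo-3,10-epoxygermacra-2,4(Z),11(13)-trien-12,8α-olide (6S,7S,8S,10R) | C=C1C(=O)O[C@H]2C[C@@]3(C)OC(=CC3=O)/C(C)=C\[C@H](O)[C@H]12
F7 | step 6 | (2S,5R)-2-tert-butyl-5-(2,2-dimethoxyethyl)-5-methyl-1,3-dioxolan-4-one | COC(OC)C[C@@]1(C)O[C@@H](OC1=O)C(C)(C)C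
F8 | step 6 | (R)-2-hydroxy-N,4,4-trimethoxy-N,2-dimethylbutanamide | COC(OC)C[C@@](C)(O)C(=O)N(C)OC
F9 | step 6 | (3R,7Z)-9-[(tert-butyldimethylsilyl)oxy]-3-hydroxy-1,1-dimethoxy-3,7-dimethylnon-7-en-5-yn-4-one | COC(OC)C[C@@](C)(O)C(=O)C#C/C(C)=C\CO[Si](C)(C)C(C)(C)C
F10 | step 6 | (2R)-5-[(2Z)-4-[(tert-butyldimethylsilyl)oxy]but-2-en-2-yl]-2-(2,2-dimethoxyethyl)-2-methylfuran-3(2H)-one | COC(OC)C[C@@]1(C)OC(=CC1=O)/C(C)=C\CO[Si](C)(C)C(C)(C)C
A1 | alternative 1 | ten-membered α′-hydroxy ynone with the 8,12-lactone closed (furanone not yet formed) | C=C1C(=O)O[C@H]2C[C@@](C)(O)C(=O)C#C/C(C)=C\[C@H](O)[C@H]12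
A2 | alternative 1 | open-chain methyl 2-(bromomethyl)enoate aldehyde (C6 silyl ether, C10 triethylsilyl ether) | O=CC[C@@](C)(O[Si](CC)(CC)CC)C(=O)C#C/C(C)=C\[C@H](O[Si](C)(C)C(C)(C)C)/C=C(\CBr)C(=O)OC
A3 | alternative 2 | (2R,3S,6R)-6-(3-diazo-2-oxobutyl)-5-methyl-2-vinyl-3,6-dihydro-2H-pyran-3-yl acetate | CC(=[N+]=[N-])C(=O)C[C@H]1O[C@H](C=C)[C@@H](OC(C)=O)C=C1C
A4 | alternative 2 | ring-expanded 11-oxabicyclo[6.2.1]undeca-4(Z),7(Z)-dien-2-one bearing the C6 acetate | C[C@@]12C/C=C\[C@@H](OC(C)=O)C=C(C)[C@@H](CC1=O)O2
A5 | alternative 3 | (2R)-5-[(2Z)-4-hydroxyhexa-2,5-dien-2-yl]-2-methyl-2-(prop-2-en-1-yl)furan-3(2H)-one | C=CC[C@@]1(C)OC(=CC1=O)/C(C)=C\[C@H](O)C=C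
A6 | alternative 3 | 6-hydroxy-1-oxo-3,10-epoxygermacra-2,4(Z),7(Z)-triene (metathesis product) | C[C@@]12C/C=C\[C@@H](O)/C=C(C)\C(=CC1=O)O2
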